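**Retrosynthetic overview**
1. The ten-membered carbocycle is closed last, by ring-closing metathesis at C1=C10 of seco-triene 32 (germacrane numbering).
2. Key step: the C7–C8 bond of 32 is made by a zinc Barbier reaction in which the β-carbon of 3-(bromomethyl)butenolide 19 (a lactone homoenolate equivalent) attacks α-acyloxy aldehyde 30. This sets C7 and C8 and unveils the α-methylene-γ-lactone.
3. Bromide 19 comes from (S)-glyceraldehyde acetonide: Still–Gennari olefination (Z-C4=C5), Brown allylation (C3), then Morita–Baylis–Hillman reaction, lactonisation and SN2′ bromination.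
4. Aldehyde 30 comes from a kinetically resolved isopropenyl carbinol (C9) esterified with (2R,3R)-epoxyangelic acid 23, itself made by Sharpless epoxidation of angelyl alcohol.
5. Ring order: oxirane (step 14), γ-lactone (step 11, carried as butenolide through step 12), ten-membered ring (step 22).

Assumption: germacrane numbering (C1–C15, lactone carbonyl C12, exocyclic methylene C13) is used for the ring carbons of all intermediates.

**Fragment 1: bromomethylbutenolide 19**

Step 1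
Reactants: 1 [(4R)-2,2-dimethyl-1,3-dioxolan-4-yl]methanol ((R)-solketal)
Product: 2 (4S)-2,2-dimethyl-1,3-dioxolane-4-carbaldehyde
Conditions: IBX (1.5 equiv), EtOAc, 75 °C; filter, use the solution directly
Reagents that add atoms: none
Why: IBX oxidation of the primary alcohol under neutral conditions gives the labile aldehyde without epimerisation; the future C6 centre is taken from the chiral pool (R→S is only a priority change).

Step 2
Reactants: 2 (4S)-2,2-dimethyl-1,3-dioxolane-4-carbaldehyde; 3 ethyl 2-[bis(2,2,2-trifluoroethoxy)phosphoryl]propanoate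
Product: 5 ethyl (2Z)-3-[(4R)-2,2-dimethyl-1,3-dioxolan-4-yl]-2-methylprop-2-enoate, via potassium phosphonate carbanion 4 (not isolated)
Conditions: KN(SiMe3)2, 18-crown-6, THF, −78 °C
Reagents that add atoms: none
Why: Still–Gennari olefination; the electron-poor phosphonate under dissociating conditions collapses the kinetic oxaphosphetane quickly and gives the Z-trisubstituted enoate that becomes the ring C4=C5 alkene.

Step 3
Reactants: 5 ethyl (2Z)-3-[(4R)-2,2-dimethyl-1,3-dioxolan-4-yl]-2-methylprop-2-enoate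
Product: 6 (2Z)-3-[(4R)-2,2-dimethyl-1,3-dioxolan-4-yl]-2-methylprop-2-en-1-ol
Conditions: iBu2AlH (2.2 equiv), CH2Cl2, −78 °C; H2O work-up
Reagents that add atoms: none
Why: 1,2-Hydride reduction of the ester at low temperature leaves the Z geometry and the acetonide untouched.

Step 4
Reactants: 6 (2Z)-3-[(4R)-2,2-dimethyl-1,3-dioxolan-4-yl]-2-methylprop-2-en-1-ol
Product: 7 (2Z)-3-[(4R)-2,2-dimethyl-1,3-dioxolan-4-yl]-2-methylprop-2-enal
Conditions: Dess–Martin periodinane, CH2Cl2, 0 °C; use at once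
Reagents that add atoms: none
Why: Dess–Martin oxidation is fast and non-basic, so the Z-α-methyl enal is obtained without Z→E isomerisation.

Step 5
Reactants: 7 (2Z)-3-[(4R)-2,2-dimethyl-1,3-dioxolan-4-yl]-2-methylprop-2-enal
Product: 9 (1Z,3S)-1-[(4R)-2,2-dimethyl-1,3-dioxolan-4-yl]-2-methylhexa-1,5-dien-3-ol, via diisopinocampheylborinate ester 8 (not isolated)
Conditions: (−)-B-allyldiisopinocampheylborane (from (+)-α-pinene), Et2O, −78 °C; then NaOH, H2O2, 0 °C → rt
Reagents that add atoms: (−)-B-allyldiisopinocampheylborane, C=CCB([C@@H]1C[C@@H]2C[C@H]([C@H]1C)C2(C)C)[C@@H]1C[C@@H]2C[C@H]([C@H]1C)C2(C)C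
Why: Brown asymmetric allylboration through a closed chair transition state; the isopinocampheyl groups direct the allyl group to the Si face of the enal and set C3 as S under reagent control.

Step 6
Reactants: 9 (1Z,3S)-1-[(4R)-2,2-dimethyl-1,3-dioxolan-4-yl]-2-methylhexa-1,5-dien-3-ol
Product: 10 (1Z,3S)-1-[(4R)-2,2-dimethyl-1,3-dioxolan-4-yl]-2-methylhexa-1,5-dien-3-yl acetate
Conditions: Ac2O, pyridine, DMAP (cat.), CH2Cl2, 0 °C → rt
Reagents that add atoms: acetic anhydride, CC(=O)OC(C)=O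
Why: DMAP-catalysed acetylation installs the C3 acetate of the target with retention.

Step 7
Reactants: 10 (1Z,3S)-1-[(4R)-2,2-dimethyl-1,3-dioxolan-4-yl]-2-methylhexa-1,5-dien-3-yl acetate
Product: 11 (2R,3Z,5S)-1,2-dihydroxy-4-methylocta-3,7-dien-5-yl acetate
Conditions: AcOH/H2O/THF (3:1:1), 40 °C
Reagents that add atoms: none
Why: Acid-catalysed hydrolysis of the terminal isopropylidene acetal; the allylic acetate and both alkenes tolerate mild aqueous acetic acid.

Step 8
Reactants: 11 (2R,3Z,5S)-1,2-dihydroxy-4-methylocta-3,7-dien-5-yl acetate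
Product: 12 (2R,3Z,5S)-4-methyl-1,2-bis[(triethylsilyl)oxy]octa-3,7-dien-5-yl acetate
Conditions: Et3SiCl (2.5 equiv), imidazole, CH2Cl2, 0 °C
Reagents that add atoms: chlorotriethylsilane, CC[Si](Cl)(CC)CC
Why: Silylation of both hydroxyls sets up the chemoselective oxidation of the primary position.

Step 9
Reactants: 12 (2R,3Z,5S)-4-methyl-1,2-bis[(triethylsilyl)oxy]octa-3,7-dien-5-yl acetate
Product: 14 (2R,3Z,5S)-4-methyl-1-oxo-2-[(triethylsilyl)oxy]octa-3,7-dien-5-yl acetate, via alkoxysulfonium chloride 13 (not isolated)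
Conditions: (COCl)2, DMSO, CH2Cl2, −78 → −40 °C; then Et3N, −78 → 0 °C
Reagents that add atoms: none
Why: Swern oxidation of a primary triethylsilyl ether directly to the aldehyde (activated DMSO desilylates the less hindered primary ether far faster than the secondary one), bringing C7 to the aldehyde level with C6–O still protected.

Step 10
Reactants: 14 (2R,3Z,5S)-4-methyl-1-oxo-2-[(triethylsilyl)oxy]octa-3,7-dien-5-yl acetate; 15 methyl prop-2-enoate (methyl acrylate)
Product: 16 methyl (3RS,4R,5Z,7S)-7-acetoxy-3-hydroxy-6-methyl-2-methylidene-4-[(triethylsilyl)oxy]deca-5,9-dienoate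
Conditions: DABCO (1 equiv), neat 15 (5 equiv), MeOH (2 equiv), 0 °C → rt
Reagents that add atoms: none
Why: Morita–Baylis–Hillman reaction forms the C7–C11 bond; the new C7 carbinol is an epimeric mixture, which does not matter because this centre becomes sp2 in step 12.

Step 11
Reactants: 16 methyl (3RS,4R,5Z,7S)-7-acetoxy-3-hydroxy-6-methyl-2-methylidene-4-[(triethylsilyl)oxy]deca-5,9-dienoate
Product: 18 (1Z,3S)-1-[(2R,3RS)-3-hydroxy-4-methylidene-5-oxooxolan-2-yl]-2-methylhexa-1,5-dien-3-yl acetate, via desilylated hydroxy ester 17 (not isolated)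
Conditions: HF·pyridine, THF, 0 °C → rt
Reagents that add atoms: none
Why: Desilylation frees the C6 hydroxyl, which lactonises onto the methyl ester to form the γ-lactone ring (C6 configuration untouched).

Step 12
Reactants: 18 (1Z,3S)-1-[(2R,3RS)-3-hydroxy-4-methylidene-5-oxooxolan-2-yl]-2-methylhexa-1,5-dien-3-yl acetate
Product: 19 (1Z,3S)-1-[(2R)-4-(bromomethyl)-5-oxo-2,5-dihydrofuran-2-yl]-2-methylhexa-1,5-dien-3-yl acetate
Conditions: PBr3 (0.4 equiv), Et2O, −20 → 0 °C
Reagents that add atoms: phosphorus tribromide, BrP(Br)Br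
Why: Allylic-transposition (SN2′) bromination of a Morita–Baylis–Hillman-type alcohol; bromide enters at C13 as the phosphite leaves C7, so both C7 epimers converge on the conjugated butenolide.

**Fragment 2: (2R,3R)-epoxyangelic acid 23**

Step 13
Reactants: 20 (2Z)-2-methylbut-2-enoic acid (angelic acid)
Product: 21 (2Z)-2-methylbut-2-en-1-ol
Conditions: LiAlH4, Et2O, 0 °C; H2O work-up
Reagents that add atoms: none
Why: 1,2-Selective hydride reduction of the acid gives the allylic alcohol with the Z geometry retained.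

Step 14
Reactants: 21 (2Z)-2-methylbut-2-en-1-ol
Product: 22 [(2S,3R)-2,3-dimethyloxiran-2-yl]methanol
Conditions: Ti(OiPr)4 (10 mol %), L-(+)-diethyl tartrate (12 mol %), tBuOOH, 4 Å molecular sieves, CH2Cl2, −20 °C
Reagents that add atoms: tert-butyl hydroperoxide, CC(C)(C)OO
Why: Sharpless asymmetric epoxidation; the L-tartrate catalyst delivers oxygen to the face that gives the (2S,3R) epoxide, and the Z alkene fixes the trans relationship of the two methyl groups.

Step 15
Reactants: 22 [(2S,3R)-2,3-dimethyloxiran-2-yl]methanol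
Product: 23 (2R,3R)-2,3-dimethyloxirane-2-carboxylic acid
Conditions: RuCl3 (2 mol %), NaIO4 (3 equiv), EtOAc/MeCN/H2O, rt
Reagents that add atoms: water, O
Why: Ruthenium tetroxide oxidation (RuCl3/NaIO4) of the primary alcohol to the acid via the aldehyde hydrate leaves the epoxide intact (2S→2R is only a priority change).

**Fragment 3: α-acyloxy aldehyde 30**

Step 16
Reactants: 24 [(tert-butyldimethylsilyl)oxy]acetaldehyde; 25 isopropenylmagnesium bromide, CH2=C(CH3)MgBr
Product: 26 rac-1-[(tert-butyldimethylsilyl)oxy]-3-methylbut-3-en-2-ol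
Conditions: THF, −78 → 0 °C; H2O quench
Reagents that add atoms: none
Why: Grignard 1,2-addition gives the racemic secondary allylic alcohol.

Step 17
Reactants: 26 rac-1-[(tert-butyldimethylsilyl)oxy]-3-methylbut-3-en-2-ol
Product: 27 (2R)-1-[(tert-butyldimethylsilyl)oxy]-3-methylbut-3-en-2-ol
Conditions: Ti(OiPr)4 (0.2 equiv), D-(−)-diisopropyl tartrate (0.24 equiv), tBuOOH (0.6 equiv), 4 Å molecular sieves, CH2Cl2, −20 °C; stop near 55% conversion
Reagents that add atoms: none
Why: Sharpless kinetic resolution; with the D-tartrate the S alcohol is epoxidised fast and the R alcohol (C9 of the target) is recovered in high ee (maximum yield 45%).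

Step 18
Reactants: 27 (2R)-1-[(tert-butyldimethylsilyl)oxy]-3-methylbut-3-en-2-ol; 23 (2R,3R)-2,3-dimethyloxirane-2-carboxylic acid
Product: 28 (2R)-1-[(tert-butyldimethylsilyl)oxy]-3-methylbut-3-en-2-yl (2R,3R)-2,3-dimethyloxirane-2-carboxylate
Conditions: DCC, DMAP (cat.), CH2Cl2, 0 °C → rt
Reagents that add atoms: none
Why: Steglich esterification proceeds with retention at C9, and any minor enantiomer carried from step 17 becomes a separable diastereomer.

Step 19
Reactants: 28 (2R)-1-[(tert-butyldimethylsilyl)oxy]-3-methylbut-3-en-2-yl (2R,3R)-2,3-dimethyloxirane-2-carboxylate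
Product: 29 (2R)-1-hydroxy-3-methylbut-3-en-2-yl (2R,3R)-2,3-dimethyloxirane-2-carboxylate
Conditions: HF·pyridine, pyridine, THF, 0 °C
Reagents that add atoms: none
Why: Buffered HF·pyridine desilylation is acidic enough to suppress secondary-to-primary acyl migration and mild toward the glycidic ester.

Step 20
Reactants: 29 (2R)-1-hydroxy-3-methylbut-3-en-2-yl (2R,3R)-2,3-dimethyloxirane-2-carboxylate
Product: 30 (2R)-3-methyl-1-oxobut-3-en-2-yl (2R,3R)-2,3-dimethyloxirane-2-carboxylate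
Conditions: Dess–Martin periodinane, CH2Cl2, 0 °C; crude aldehyde used at once
Reagents that add atoms: none
Why: Dess–Martin oxidation under non-basic conditions gives the α-acyloxy-β,γ-unsaturated aldehyde without C9 epimerisation or alkene migration.

**Fragment union and ring closure**

Step 21 (key step)
Reactants: 19 (1Z,3S)-1-[(2R)-4-(bromomethyl)-5-oxo-2,5-dihydrofuran-2-yl]-2-methylhexa-1,5-dien-3-yl acetate; 30 (2R)-3-methyl-1-oxobut-3-en-2-yl (2R,3R)-2,3-dimethyloxirane-2-carboxylate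
Product: 32 (1Z,3S)-1-[(2R,3R)-3-{(1R,2R)-2-{[(2R,3R)-2,3-dimethyloxirane-2-carbonyl]oxy}-1-hydroxy-3-methylbut-3-en-1-yl}-4-methylidene-5-oxooxolan-2-yl]-2-methylhexa-1,5-dien-3-yl acetate, via allylzinc bromide 31 (not isolated)
Conditions: Zn dust (activated), 19 (1.3 equiv), THF/sat. aq. NH4Cl (2:1), 0 °C → rt
Reagents that add atoms: none
Why: Zinc Barbier allylation with a 3-(halomethyl)butenolide, whose β-carbon C7 (an acceptor carbon in the butenolide) reacts as a homoenolate-type nucleophile with the aldehyde carbon C8 in an SE2′ sense, so the α-methylene-γ-lactone appears as the C7–C8 bond forms; C8 adds anti to the C6 side chain (trans-lactone, 7R), and the closed chair transition state with the aldehyde residue equatorial, helped by zinc chelation to the C9 acyloxy group, gives 8R (8,9-syn), while the aqueous NH4Cl medium protonates the alkoxide before acyl shift or translactonisation.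

Step 22
Reactants: 32 (seco-triene, name as in step 21)
Product: 33 (3aR,4R,5R,6Z,9S,10Z,11aR)-9-acetoxy-4-hydroxy-6,10-dimethyl-3-methylidene-2-oxo-2,3,3a,4,5,8,9,11a-octahydrocyclodeca[b]furan-5-yl (2R,3R)-2,3-dimethyloxirane-2-carboxylate (CNP0137407.10)
Conditions: RuCl2(=CH-C6H4-2-OiPr)(H2IMes) (second-generation Hoveyda–Grubbs catalyst, 15 mol %), toluene, 0.5 mM, 80 °C
Reagents that add atoms: none
Why: Ring-closing metathesis; the catalyst loads on the allyl terminus and closes onto the isopropenyl group, the ten-membered ring (held by the trans-lactone and the Z-C4=C5 alkene) enforcing the cis (Z) C1=C10 alkene, and the exocyclic methylene is spared because closure onto it would give a strained bridgehead-type alkene.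

**Compound list**
1 | [(4R)-2,2-dimethyl-1,3-dioxolan-4-yl]methanol ((R)-solketal) | CC1(C)OC[C@@H](CO)O1 | starting material
2 | (4S)-2,2-dimethyl-1,3-dioxolane-4-carbaldehyde | CC1(C)OC[C@@H](C=O)O1 | intermediate
3 | ethyl 2-[bis(2,2,2-trifluoroethoxy)phosphoryl]propanoate | CCOC(=O)C(C)P(=O)(OCC(F)(F)F)OCC(F)(F)F | starting material
4 | potassium salt of the carbanion of 3 | CCOC(=O)[C-](C)P(=O)(OCC(F)(F)F)OCC(F)(F)F.[K+] | intermediate (not isolated)
5 | ethyl (2Z)-3-[(4R)-2,2-dimethyl-1,3-dioxolan-4-yl]-2-methylprop-2-enoate | CC1(C)OC[C@@H](/C=C(/C)C(=O)OCC)O1 | intermediate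
6 | (2Z)-3-[(4R)-2,2-dimethyl-1,3-dioxolan-4-yl]-2-methylprop-2-en-1-ol | CC1(C)OC[C@@H](/C=C(/C)CO)O1 | intermediate
7 | (2Z)-3-[(4R)-2,2-dimethyl-1,3-dioxolan-4-yl]-2-methylprop-2-enal | CC1(C)OC[C@@H](/C=C(/C)C=O)O1 | intermediate
8 | (1Z,3S)-1-[(4R)-2,2-dimethyl-1,3-dioxolan-4-yl]-2-methylhexa-1,5-dien-3-yl diisopinocampheylborinate | CC1(C)OC[C@@H](/C=C(/C)[C@@H](OB([C@@H]2C[C@@H]3C[C@H]([C@H]2C)C3(C)C)[C@@H]2C[C@@H]3C[C@H]([C@H]2C)C3(C)C)CC=C)O1 | intermediate (not isolated)
9 | (1Z,3S)-1-[(4R)-2,2-dimethyl-1,3-dioxolan-4-yl]-2-methylhexa-1,5-dien-3-ol | CC1(C)OC[C@@H](/C=C(/C)[C@@H](O)CC=C)O1 | intermediate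
10 | (1Z,3S)-1-[(4R)-2,2-dimethyl-1,3-dioxolan-4-yl]-2-methylhexa-1,5-dien-3-yl acetate | CC1(C)OC[C@@H](/C=C(/C)[C@@H](OC(C)=O)CC=C)O1 | intermediate
11 | (2R,3Z,5S)-1,2-dihydroxy-4-methylocta-3,7-dien-5-yl acetate | OC[C@H](O)/C=C(/C)[C@@H](OC(C)=O)CC=C | intermediate
12 | (2R,3Z,5S)-4-methyl-1,2-bis[(triethylsilyl)oxy]octa-3,7-dien-5-yl acetate | CC[Si](CC)(CC)OC[C@H](O[Si](CC)(CC)CC)/C=C(/C)[C@@H](OC(C)=O)CC=C | intermediate
13 | {[(2R,3Z,5S)-5-acetoxy-4-methyl-2-[(triethylsilyl)oxy]octa-3,7-dien-1-yl]oxy}dimethylsulfonium chloride | C[S+](C)OC[C@H](O[Si](CC)(CC)CC)/C=C(/C)[C@@H](OC(C)=O)CC=C.[Cl-] | intermediate (not isolated)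
14 | (2R,3Z,5S)-4-methyl-1-oxo-2-[(triethylsilyl)oxy]octa-3,7-dien-5-yl acetate | O=C[C@H](O[Si](CC)(CC)CC)/C=C(/C)[C@@H](OC(C)=O)CC=C | intermediate
15 | methyl prop-2-enoate (methyl acrylate) | C=CC(=O)OC | starting material
16 | methyl (3RS,4R,5Z,7S)-7-acetoxy-3-hydroxy-6-methyl-2-methylidene-4-[(triethylsilyl)oxy]deca-5,9-dienoate (C7 epimers) | COC(=O)C(=C)C(O)[C@H](O[Si](CC)(CC)CC)/C=C(/C)[C@@H](OC(C)=O)CC=C | intermediate
17 | methyl (3RS,4R,5Z,7S)-7-acetoxy-3,4-dihydroxy-6-methyl-2-methylidenedeca-5,9-dienoate | COC(=O)C(=C)C(O)[C@H](O)/C=C(/C)[C@@H](OC(C)=O)CC=C | intermediate (not isolated)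
18 | (1Z,3S)-1-[(2R,3RS)-3-hydroxy-4-methylidene-5-oxooxolan-2-yl]-2-methylhexa-1,5-dien-3-yl acetate | C=C1C(O)[C@@H](/C=C(/C)[C@@H](OC(C)=O)CC=C)OC1=O | intermediate
19 | (1Z,3S)-1-[(2R)-4-(bromomethyl)-5-oxo-2,5-dihydrofuran-2-yl]-2-methylhexa-1,5-dien-3-yl acetate | BrCC1=C[C@@H](/C=C(/C)[C@@H](OC(C)=O)CC=C)OC1=O | intermediate
20 | (2Z)-2-methylbut-2-enoic acid (angelic acid) | C/C=C(/C)C(=O)O | starting material
21 | (2Z)-2-methylbut-2-en-1-ol | C/C=C(/C)CO | intermediate
22 | [(2S,3R)-2,3-dimethyloxiran-2-yl]methanol | OC[C@]1(C)O[C@@H]1C | intermediate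
23 | (2R,3R)-2,3-dimethyloxirane-2-carboxylic acid | OC(=O)[C@]1(C)O[C@@H]1C | intermediate
24 | [(tert-butyldimethylsilyl)oxy]acetaldehyde | CC(C)(C)[Si](C)(C)OCC=O | starting material
25 | isopropenylmagnesium bromide | CC(=C)[Mg]Br | starting material
26 | rac-1-[(tert-butyldimethylsilyl)oxy]-3-methylbut-3-en-2-ol (racemate) | C=C(C)C(O)CO[Si](C)(C)C(C)(C)C | intermediate
27 | (2R)-1-[(tert-butyldimethylsilyl)oxy]-3-methylbut-3-en-2-ol | C=C(C)[C@@H](O)CO[Si](C)(C)C(C)(C)C | intermediate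
28 | (2R)-1-[(tert-butyldimethylsilyl)oxy]-3-methylbut-3-en-2-yl (2R,3R)-2,3-dimethyloxirane-2-carboxylate | C=C(C)[C@@H](OC(=O)[C@]1(C)O[C@@H]1C)CO[Si](C)(C)C(C)(C)C | intermediate
29 | (2R)-1-hydroxy-3-methylbut-3-en-2-yl (2R,3R)-2,3-dimethyloxirane-2-carboxylate | C=C(C)[C@@H](OC(=O)[C@]1(C)O[C@@H]1C)CO | intermediate
30 | (2R)-3-methyl-1-oxobut-3-en-2-yl (2R,3R)-2,3-dimethyloxirane-2-carboxylate | C=C(C)[C@@H](OC(=O)[C@]1(C)O[C@@H]1C)C=O | intermediate
31 | bromo{[(5R)-5-[(1Z,3S)-3-acetoxy-2-methylhexa-1,5-dien-1-yl]-2-oxo-2,5-dihydrofuran-3-yl]methyl}zinc | Br[Zn]CC1=C[C@@H](/C=C(/C)[C@@H](OC(C)=O)CC=C)OC1=O | intermediate (not isolated)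
32 | (1Z,3S)-1-[(2R,3R)-3-{(1R,2R)-2-{[(2R,3R)-2,3-dimethyloxirane-2-carbonyl]oxy}-1-hydroxy-3-methylbut-3-en-1-yl}-4-methylidene-5-oxooxolan-2-yl]-2-methylhexa-1,5-dien-3-yl acetate | C=C1C(=O)O[C@H](/C=C(/C)[C@@H](OC(C)=O)CC=C)[C@H]1[C@@H](O)[C@H](OC(=O)[C@]2(C)O[C@@H]2C)C(C)=C | intermediate
33 | (3aR,4R,5R,6Z,9S,10Z,11aR)-9-acetoxy-4-hydroxy-6,10-dimethyl-3-methylidene-2-oxo-2,3,3a,4,5,8,9,11a-octahydrocyclodeca[b]furan-5-yl (2R,3R)-2,3-dimethyloxirane-2-carboxylate (CNP0137407.10) | C=C1C(=O)O[C@@H]2/C=C(/C)[C@@H](OC(C)=O)C/C=C(/C)[C@@H](OC(=O)[C@]3(C)O[C@@H]3C)[C@H](O)[C@@H]12 | target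

**Step count and risk**
Total: 22 steps. Longest linear sequence: 14 steps (steps 1–12, 21, 22).

Most likely to fail, first: step 21. The chair transition state demands attack on the aldehyde face that the Felkin–Anh (polar) model for an α-acyloxy aldehyde disfavours, so the C8 epimer may compete; 30 can also epimerise at C9 and the product can suffer acyl shift. The fallback sets out from hydroxy lactone 18 and aldehyde 30 and returns to the route at 32. Alcohol 18 is acetylated (Ac2O, pyridine) to (1Z,3S)-1-[(2R,3RS)-3-acetoxy-4-methylidene-5-oxooxolan-2-yl]-2-methylhexa-1,5-dien-3-yl acetate F1. F1 is ionised at the activated allylic acetate by Pd(PPh3)4 (zerovalent palladium, 5 mol %) and reduced in the same flask by indium monoiodide, InI, in THF/H2O in the presence of 30. The allylindium species formed this way is a stronger chelator of α-oxygenated aldehydes than the zinc reagent and should favour the 8,9-syn adduct 32.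

Second: step 22. A ten-membered ring with a new trisubstituted alkene next to a bulky acyloxy group may close slowly, dimerise, or engage the conjugated methylene. The fallback sets out from 32 and returns at 33. Dimethylamine (1.2 equiv, THF, 0 °C) is added to the exocyclic methylene to give (1Z,3S)-1-[(2R,3R,4RS)-4-[(dimethylamino)methyl]-3-{(1R,2R)-2-{[(2R,3R)-2,3-dimethyloxirane-2-carbonyl]oxy}-1-hydroxy-3-methylbut-3-en-1-yl}-5-oxooxolan-2-yl]-2-methylhexa-1,5-dien-3-yl acetate F2. F2 is cyclised as its camphorsulfonate salt with RuCl2(=CHPh)(PCy3)(H2IMes) (second-generation Grubbs catalyst) in toluene at 80 °C to (3RS,3aR,4R,5R,6Z,9S,10Z,11aR)-9-acetoxy-3-[(dimethylamino)methyl]-4-hydroxy-6,10-dimethyl-2-oxo-2,3,3a,4,5,8,9,11a-octahydrocyclodeca[b]furan-5-yl (2R,3R)-2,3-dimethyloxirane-2-carboxylate F3. Quaternisation with MeI gives the trimethylammonium iodide of F3, {[(3RS,3aR,4R,5R,6Z,9S,10Z,11aR)-9-acetoxy-5-{[(2R,3R)-2,3-dimethyloxirane-2-carbonyl]oxy}-4-hydroxy-6,10-dimethyl-2-oxo-2,3,3a,4,5,8,9,11a-octahydrocyclodeca[b]furan-3-yl]methyl}trimethylammonium iodide F4, which eliminates on stirring with aqueous NaHCO3 to restore the methylene lactone 33. The basic amine steps carry their own risk of 9→8 acyl shift and must be kept cold and short.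

Third: step 10. Aldehyde 14 carries an acidic, doubly activated C6–H, and a slow amine-catalysed reaction may epimerise C6 or move the C4=C5 alkene into conjugation. The fallback sets out from 14 and returns at 16. Methyl propiolate is hydroaluminated with iBu2AlH and N-methylmorpholine N-oxide in THF at 0 °C to [1-(methoxycarbonyl)ethenyl]bis(2-methylpropyl)alumane F5, a preformed α-metallated acrylate. F5 adds to 14 within hours without an amine base and gives 16 after aqueous work-up.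

**Further compounds**
F1 | step 21 | (1Z,3S)-1-[(2R,3RS)-3-acetoxy-4-methylidene-5-oxooxolan-2-yl]-2-methylhexa-1,5-dien-3-yl acetate | C=C1C(OC(C)=O)[C@@H](/C=C(/C)[C@@H](OC(C)=O)CC=C)OC1=O
F2 | step 22 | (1Z,3S)-1-[(2R,3R,4RS)-4-[(dimethylamino)methyl]-3-{(1R,2R)-2-{[(2R,3R)-2,3-dimethyloxirane-2-carbonyl]oxy}-1-hydroxy-3-methylbut-3-en-1-yl}-5-oxooxolan-2-yl]-2-methylhexa-1,5-dien-3-yl acetate | CN(C)CC1C(=O)O[C@H](/C=C(/C)[C@@H](OC(C)=O)CC=C)[C@H]1[C@@H](O)[C@H](OC(=O)[C@]2(C)O[C@@H]2C)C(C)=C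
F3 | step 22 | (3RS,3aR,4R,5R,6Z,9S,10Z,11aR)-9-acetoxy-3-[(dimethylamino)methyl]-4-hydroxy-6,10-dimethyl-2-oxo-2,3,3a,4,5,8,9,11a-octahydrocyclodeca[b]furan-5-yl (2R,3R)-2,3-dimethyloxirane-2-carboxylate | CN(C)CC1C(=O)O[C@@H]2/C=C(/C)[C@@H](OC(C)=O)C/C=C(/C)[C@@H](OC(=O)[C@]3(C)O[C@@H]3C)[C@H](O)[C@@H]12
F4 | step 22 | {[(3RS,3aR,4R,5R,6Z,9S,10Z,11aR)-9-acetoxy-5-{[(2R,3R)-2,3-dimethyloxirane-2-carbonyl]oxy}-4-hydroxy-6,10-dimethyl-2-oxo-2,3,3a,4,5,8,9,11a-octahydrocyclodeca[b]furan-3-yl]methyl}trimethylammonium iodide | C[N+](C)(C)CC1C(=O)O[C@@H]2/C=C(/C)[C@@H](OC(C)=O)C/C=C(/C)[C@@H](OC(=O)[C@]3(C)O[C@@H]3C)[C@H](O)[C@@H]12.[I-]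
F5 | step 10 | [1-(methoxycarbonyl)ethenyl]bis(2-methylpropyl)alumane | C=C(C(=O)OC)[Al](CC(C)C)CC(C)C
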